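The carbocycle of the tetrahydrochromone (C4a–C5–C6–C7–C8–C8a) is opened at C6–C7. Its cis-6,7-diol lies on the face opposite the C5 aryloxy and C8 hydroxyl groups, so it is traced back to a C6=C7 alkene. Ring-closing metathesis of a 4-pyranone carrying a (1R)-1-aryloxyallyl arm on C4a and a (1S)-1-silyloxyallyl arm on C8a forms C6=C7 and the six-membered ring in one operation and leaves both oxygenated stereocentres untouched. Osmylation anti to both then sets C6 and C7. The precursor comes from a masked triketone (C8 from (S)-vinylglycolate) joined to a chromonyloxyallene by palladium-catalysed hydrocarbonation, followed by cyclodehydration.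

Key step: step 11

Remarks on the chemistry (assumptions):
- Chromone numbering (C2–C8a) is used for the pyranone-containing half; primed locants denote the aryl chromone.
- The target SMILES reads as 5S,6S,7R,8S: the C5 aryloxy and C8 hydroxyl groups are cis to each other, and the 6,7-diol is cis and on the other face.
- Methyl (S)-2-hydroxybut-3-enoate is assumed to be available in enantiopure form.
- The bisphosphine enantiomer in step 9 is the one that delivers the 1R ether carbon; the sense is checked in a trial run.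
- Conjugate bases generated in the flask (acetylide, enolates, phenoxides) are treated as forms of the numbered parent compounds.

Step 1
Reactants: 1 4-phenylbut-1-yne; 2 N-methoxy-N-methylacetamide
Product: 3 6-phenylhex-3-yn-2-one
Conditions: n-BuLi, THF, −78 °C; then 2, −78 → 0 °C; aq NH4Cl
Reagents that add atoms: none
Why: Acylation of a lithium acetylide with a Weinreb amide should stop at the ynone, because the chelated tetrahedral adduct collapses only on work-up.

Step 2
Reactants: 3 6-phenylhex-3-yn-2-one
Product: 4 (E)-4-methoxy-6-phenylhex-3-en-2-one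
Conditions: NaOMe (0.1 equiv), MeOH, 0 °C → rt
Reagents that add atoms: methanol, CO
Why: Base-catalysed oxa-Michael addition of methanol to the ynone should place the methoxy group on the β-carbon and give the more stable E vinylogous ester, whose double-bond geometry is lost again in step 10.

Step 3
Reactants: 5 methyl (S)-2-hydroxybut-3-enoate
Product: 6 methyl (S)-2-[(tert-butyldimethylsilyl)oxy]but-3-enoate
Conditions: TBSCl, imidazole, DMF, 0 °C → rt
Reagents that add atoms: tert-butyldimethylsilyl chloride, CC(C)(C)[Si](C)(C)Cl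
Why: Silylation of a secondary alcohol under imidazole catalysis does not touch the stereocentre.

Step 4
Reactants: 4 (E)-4-methoxy-6-phenylhex-3-en-2-one (2.2 equiv); 6 methyl (S)-2-[(tert-butyldimethylsilyl)oxy]but-3-enoate
Product: 7 (3S,7E)-3-[(tert-butyldimethylsilyl)oxy]-8-methoxy-10-phenyldeca-1,7-diene-4,6-dione (largely enolised)
Conditions: LiN(SiMe3)2 (2.2 equiv), THF, −78 °C; then 6, −78 → −20 °C; AcOH quench
Reagents that add atoms: none
Why: Crossed Claisen condensation of the kinetic methyl-side enolate of the β-methoxy enone with the activated α-silyloxy ester should outpace α-deprotonation of the ester at low temperature, and the second equivalent of enolate stores the product as its diketonate, so the future C8 centre keeps its S configuration.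

Step 5
Reactants: 8 2',4',5'-trihydroxyacetophenone; 9 3-phenylpropanoyl chloride
Product: 11 6,7-dihydroxy-2-(2-phenylethyl)-4H-chromen-4-one, via aryl 1,3-diketone 10 (not isolated)
Conditions: LiN(SiMe3)2 (5 equiv), THF, −78 °C; 9, −78 °C → rt; then AcOH, H2SO4 (cat.), 95 °C
Reagents that add atoms: none
Why: The phenoxide-enolate polyanion should be acylated at carbon (any O-acylated material converges on the same diketone by Baker–Venkataraman acyl transfer), and acid-catalysed cyclodehydration then closes the chromone without protecting groups.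

Step 6
Reactants: 11 6,7-dihydroxy-2-(2-phenylethyl)-4H-chromen-4-one
Product: 12 6-hydroxy-7-(methoxymethoxy)-2-(2-phenylethyl)-4H-chromen-4-one
Conditions: MOMCl (1.05 equiv), K2CO3 (1.05 equiv), acetone, 0 °C
Reagents that add atoms: chloromethyl methyl ether, COCCl
Why: In this Williamson-type alkylation with limiting weak base, the 7-OH (para to the C4 carbonyl and the more acidic phenol) should be the one deprotonated and alkylated, leaving the 6-OH free.

Step 7
Reactants: 12 6-hydroxy-7-(methoxymethoxy)-2-(2-phenylethyl)-4H-chromen-4-one; 13 propargyl bromide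
Product: 14 7-(methoxymethoxy)-2-(2-phenylethyl)-6-(prop-2-yn-1-yloxy)-4H-chromen-4-one
Conditions: K2CO3, DMF, rt
Reagents that add atoms: none
Why: Williamson ether synthesis on the remaining phenol with a reactive propargylic bromide; the MOM ether is stable to carbonate.

Step 8
Reactants: 14 7-(methoxymethoxy)-2-(2-phenylethyl)-6-(prop-2-yn-1-yloxy)-4H-chromen-4-one
Product: 15 7-(methoxymethoxy)-2-(2-phenylethyl)-6-(propa-1,2-dien-1-yloxy)-4H-chromen-4-one
Conditions: KOtBu (0.3 equiv), THF, 0 °C → rt
Reagents that add atoms: none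
Why: Base-catalysed propargyl-to-allenyl prototropic isomerisation of an aryl propargyl ether should stop at the oxygen-stabilised aryloxyallene, and the hindered alkoxide does not open the chromone.

Step 9
Reactants: 7 (3S,7E)-3-[(tert-butyldimethylsilyl)oxy]-8-methoxy-10-phenyldeca-1,7-diene-4,6-dione; 15 7-(methoxymethoxy)-2-(2-phenylethyl)-6-(propa-1,2-dien-1-yloxy)-4H-chromen-4-one (1.2 equiv)
Product: 16 (3S)-3-[(tert-butyldimethylsilyl)oxy]-8-methoxy-5-[(1R)-1-{[7-(methoxymethoxy)-4-oxo-2-(2-phenylethyl)-4H-chromen-6-yl]oxy}prop-2-en-1-yl]-10-phenyldeca-1,7-diene-4,6-dione (C5 epimers and enol tautomers)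
Conditions: Pd2(dba)3·CHCl3 (2.5 mol %), trans-N,N'-bis[2-(diphenylphosphino)benzoyl]cyclohexane-1,2-diamine (7.5 mol %, used as whichever enantiomer gives 16), PhCO2H (10 mol %), CH2Cl2, rt
Reagents that add atoms: none
Why: In this palladium-catalysed hydrocarbonation of an oxygen-substituted allene with a 1,3-dicarbonyl pronucleophile, a palladium hydride adds to the allene, the diketone attacks the oxygen-bearing terminus of the aryloxy-substituted π-allyl complex to give the branched allyl aryl ether, and the chiral pocket of the ligand (catalyst control) sets the 1R ether carbon, while the weakly acidic medium keeps the adduct protonated and so disfavours β-elimination of the aryloxide.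

Step 10
Reactants: 16 (3S)-3-[(tert-butyldimethylsilyl)oxy]-8-methoxy-5-[(1R)-1-{[7-(methoxymethoxy)-4-oxo-2-(2-phenylethyl)-4H-chromen-6-yl]oxy}prop-2-en-1-yl]-10-phenyldeca-1,7-diene-4,6-dione
Product: 17 2-[(1S)-1-[(tert-butyldimethylsilyl)oxy]prop-2-en-1-yl]-3-[(1R)-1-{[7-(methoxymethoxy)-4-oxo-2-(2-phenylethyl)-4H-chromen-6-yl]oxy}prop-2-en-1-yl]-6-(2-phenylethyl)-4H-pyran-4-one
Conditions: PPTS (0.3 equiv), 4 Å MS, toluene, 50 °C (16 used directly after a short silica plug)
Reagents that add atoms: none
Why: Acid-catalysed cyclodehydration (intramolecular oxa-Michael addition of the enol oxygen on the C8a carbonyl to the β-methoxy enone, then loss of methanol) should close the 4-pyranone in the only possible regiochemistry, make C4a sp2 so that β-elimination of the aryloxide is no longer possible, and leave both stereocentres, the silyl ether and the MOM ether intact under this weak acid with sieves trapping the methanol.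

Step 11
Reactants: 17 2-[(1S)-1-[(tert-butyldimethylsilyl)oxy]prop-2-en-1-yl]-3-[(1R)-1-{[7-(methoxymethoxy)-4-oxo-2-(2-phenylethyl)-4H-chromen-6-yl]oxy}prop-2-en-1-yl]-6-(2-phenylethyl)-4H-pyran-4-one
Product: 18 (5R,8S)-8-[(tert-butyldimethylsilyl)oxy]-5-{[7-(methoxymethoxy)-4-oxo-2-(2-phenylethyl)-4H-chromen-6-yl]oxy}-2-(2-phenylethyl)-5,8-dihydro-4H-chromen-4-one (C5 and C8 oxygens cis)
Conditions: second-generation Grubbs catalyst (H2IMes)(PCy3)Cl2Ru=CHPh (5 mol %), 1,4-benzoquinone (10 mol %), CH2Cl2 (5 mM), 40 °C
Reagents that add atoms: none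
Why: In this ring-closing olefin metathesis the ruthenium benzylidene exchanges with one terminal vinyl group, the new alkylidene adds across the second vinyl group to a ruthenacyclobutane, and cycloreversion releases ethylene and forms the C6=C7 bond. The closest known reaction type is the metathesis closure of 1,2-bis(1-oxyallyl)arenes and of 1,7-dienes with allylic oxygen substituents to 1,4-dihydronaphthalenes and conduritol-type cyclohexenes. The six-membered carbocycle C4a–C5–C6–C7–C8–C8a is closed by joining the two vinyl termini, which are held side by side on the adjacent sp2 carbons C4a and C8a, so cyclisation should win over oligomerisation at high dilution. No stereocentre is formed, and C5 and C8 keep their configuration because no bond at these carbons takes part. The step needs chemoselectivity for the two monosubstituted alkenes, which is secured because the pyranone and chromone double bonds are tri- or tetrasubstituted, carbonyl-conjugated and electron-poor; it also needs suppression of double-bond migration and of 1,4-elimination of the phenol, addressed by 1,4-benzoquinone, neutral conditions and immediate use of 18 in step 12.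

Step 12
Reactants: 18 (5R,8S)-8-[(tert-butyldimethylsilyl)oxy]-5-{[7-(methoxymethoxy)-4-oxo-2-(2-phenylethyl)-4H-chromen-6-yl]oxy}-2-(2-phenylethyl)-5,8-dihydro-4H-chromen-4-one
Product: 19 (5S,6S,7R,8S)-8-[(tert-butyldimethylsilyl)oxy]-6,7-dihydroxy-5-{[7-(methoxymethoxy)-4-oxo-2-(2-phenylethyl)-4H-chromen-6-yl]oxy}-2-(2-phenylethyl)-5,6,7,8-tetrahydro-4H-chromen-4-one
Conditions: OsO4 (5 mol %), NMO (2 equiv), acetone/H2O (8:1), 0 °C → rt
Reagents that add atoms: osmium tetroxide, O=[Os](=O)(=O)=O; N-methylmorpholine N-oxide, C[N+]1([O-])CCOCC1; water, O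
Why: Catalytic osmylation adds both oxygens suprafacially to the only unconjugated alkene, and OsO4 should approach the face of the nearly planar cyclohexadiene ring opposite the cis-disposed C5 aryloxy and C8 silyloxy groups (steric control by both allylic substituents), which sets C6 (S) and C7 (R) as the cis-diol anti to both neighbours.

Step 13
Reactants: 19 (5S,6S,7R,8S)-8-[(tert-butyldimethylsilyl)oxy]-6,7-dihydroxy-5-{[7-(methoxymethoxy)-4-oxo-2-(2-phenylethyl)-4H-chromen-6-yl]oxy}-2-(2-phenylethyl)-5,6,7,8-tetrahydro-4H-chromen-4-one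
Product: 20 (5S,6S,7R,8S)-6,7,8-trihydroxy-5-{[7-hydroxy-4-oxo-2-(2-phenylethyl)-4H-chromen-6-yl]oxy}-2-(2-phenylethyl)-5,6,7,8-tetrahydro-4H-chromen-4-one (target)
Conditions: HCl (1.25 M in MeOH), 0 °C → rt
Reagents that add atoms: none
Why: Acid-catalysed methanolysis should cleave the aryl methoxymethyl acetal and the secondary silyl ether in one operation under conditions mild enough to leave the C5 alkyl aryl ether, both pyranone rings and the four stereocentres untouched.

Compound list
1 | 4-phenylbut-1-yne | C#CCCc1ccccc1 | starting material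
2 | N-methoxy-N-methylacetamide | CC(=O)N(C)OC | starting material
3 | 6-phenylhex-3-yn-2-one | CC(=O)C#CCCc1ccccc1 | intermediate
4 | (E)-4-methoxy-6-phenylhex-3-en-2-one | CC(=O)/C=C(/OC)CCc1ccccc1 | intermediate
5 | methyl (S)-2-hydroxybut-3-enoate | COC(=O)[C@@H](O)C=C | starting material
6 | methyl (S)-2-[(tert-butyldimethylsilyl)oxy]but-3-enoate | COC(=O)[C@@H](O[Si](C)(C)C(C)(C)C)C=C | intermediate
7 | (3S,7E)-3-[(tert-butyldimethylsilyl)oxy]-8-methoxy-10-phenyldeca-1,7-diene-4,6-dione | C=C[C@H](O[Si](C)(C)C(C)(C)C)C(=O)CC(=O)/C=C(/OC)CCc1ccccc1 | intermediate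
8 | 2',4',5'-trihydroxyacetophenone | CC(=O)c1cc(O)c(O)cc1O | starting material
9 | 3-phenylpropanoyl chloride | O=C(Cl)CCc1ccccc1 | starting material
10 | 5-phenyl-1-(2,4,5-trihydroxyphenyl)pentane-1,3-dione | O=C(CC(=O)CCc1ccccc1)c1cc(O)c(O)cc1O | intermediate
11 | 6,7-dihydroxy-2-(2-phenylethyl)-4H-chromen-4-one | O=c1cc(CCc2ccccc2)oc2cc(O)c(O)cc12 | intermediate
12 | 6-hydroxy-7-(methoxymethoxy)-2-(2-phenylethyl)-4H-chromen-4-one | O=c1cc(CCc2ccccc2)oc2cc(OCOC)c(O)cc12 | intermediate
13 | propargyl bromide | C#CCBr | starting material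
14 | 7-(methoxymethoxy)-2-(2-phenylethyl)-6-(prop-2-yn-1-yloxy)-4H-chromen-4-one | O=c1cc(CCc2ccccc2)oc2cc(OCOC)c(OCC#C)cc12 | intermediate
15 | 7-(methoxymethoxy)-2-(2-phenylethyl)-6-(propa-1,2-dien-1-yloxy)-4H-chromen-4-one | O=c1cc(CCc2ccccc2)oc2cc(OCOC)c(OC=C=C)cc12 | intermediate
16 | (3S)-3-[(tert-butyldimethylsilyl)oxy]-8-methoxy-5-[(1R)-1-{[7-(methoxymethoxy)-4-oxo-2-(2-phenylethyl)-4H-chromen-6-yl]oxy}prop-2-en-1-yl]-10-phenyldeca-1,7-diene-4,6-dione | C=C[C@H](O[Si](C)(C)C(C)(C)C)C(=O)C([C@H](Oc1cc2c(=O)cc(CCc3ccccc3)oc2cc1OCOC)C=C)C(=O)/C=C(/OC)CCc1ccccc1 | intermediate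
17 | 2-[(1S)-1-[(tert-butyldimethylsilyl)oxy]prop-2-en-1-yl]-3-[(1R)-1-{[7-(methoxymethoxy)-4-oxo-2-(2-phenylethyl)-4H-chromen-6-yl]oxy}prop-2-en-1-yl]-6-(2-phenylethyl)-4H-pyran-4-one | O=c1cc(CCc2ccccc2)oc([C@@H](O[Si](C)(C)C(C)(C)C)C=C)c1[C@H](Oc1cc3c(=O)cc(CCc4ccccc4)oc3cc1OCOC)C=C | intermediate
18 | (5R,8S)-8-[(tert-butyldimethylsilyl)oxy]-5-{[7-(methoxymethoxy)-4-oxo-2-(2-phenylethyl)-4H-chromen-6-yl]oxy}-2-(2-phenylethyl)-5,8-dihydro-4H-chromen-4-one | O=c1cc(CCc2ccccc2)oc2c1[C@H](Oc1cc3c(=O)cc(CCc4ccccc4)oc3cc1OCOC)C=C[C@@H]2O[Si](C)(C)C(C)(C)C | intermediate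
19 | (5S,6S,7R,8S)-8-[(tert-butyldimethylsilyl)oxy]-6,7-dihydroxy-5-{[7-(methoxymethoxy)-4-oxo-2-(2-phenylethyl)-4H-chromen-6-yl]oxy}-2-(2-phenylethyl)-5,6,7,8-tetrahydro-4H-chromen-4-one | O=c1cc(CCc2ccccc2)oc2c1[C@H](Oc1cc3c(=O)cc(CCc4ccccc4)oc3cc1OCOC)[C@@H](O)[C@@H](O)[C@@H]2O[Si](C)(C)C(C)(C)C | intermediate
20 | (5S,6S,7R,8S)-6,7,8-trihydroxy-5-{[7-hydroxy-4-oxo-2-(2-phenylethyl)-4H-chromen-6-yl]oxy}-2-(2-phenylethyl)-5,6,7,8-tetrahydro-4H-chromen-4-one | O=c1cc(CCc2ccccc2)oc2c1[C@H](Oc1cc3c(=O)cc(CCc4ccccc4)oc3cc1O)[C@@H](O)[C@@H](O)[C@@H]2O | target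

Total step count: 13
Longest linear sequence: 9 steps (8 → 11 → 12 → 14 → 15 → 16 → 17 → 18 → 19 → 20; steps 5–13)

Steps most likely to fail

1. Step 9. What may go wrong: β-elimination of the aryloxide from the doubly activated adduct, premature cyclisation of 7 to a pyranone that is no longer a pronucleophile, or insufficient facial control by the catalyst against the existing C8 centre. The fallback sets out from 7 and comes back at 17, and it makes the C5–O bond only after C4a has become sp2. Bromination of 7 at the central carbon (NBS, CH2Cl2, 0 °C) should give the bromodiketone F1. Cyclodehydration as in step 10 should give the 3-bromopyranone F2. Stille coupling with (E)-3-(tributylstannyl)prop-2-en-1-ol (Pd(PPh3)4, CuI, DMF) should give the allylic alcohol F3. ClCO2Me and pyridine should convert it into the methyl carbonate F4. Iridium-catalysed branched-selective allylic etherification of F4 with the lithium phenoxide of 12 ([Ir(cod)Cl]2, chiral BINOL-derived phosphoramidite, THF, 50 °C) should then deliver 17, with the C5 configuration set by the ligand.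

2. Step 11. What may go wrong: 1,4-elimination of the phenol from the 5,8-dihydrochromone with aromatisation, migration of a terminal double bond by ruthenium hydride species, or sequestration of the carbene by the C4 carbonyl. The fallback sets out from 17 and comes back at 19, closing the same C6–C7 bond reductively at the diol oxidation level. Ozonolysis of both vinyl groups (O3, CH2Cl2/MeOH, −78 °C, indicator-controlled; then Me2S) should give the dialdehyde F5. Intramolecular pinacol coupling (SmI2, t-BuOH, THF, −78 °C) should then give 19 directly, because six-membered pinacol cyclisations of this type form the cis-diol anti to the two flanking oxygen substituents.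

3. Step 4. What may go wrong: proton transfer from the α-carbon of the silyloxy ester to the enolate, with racemisation of the future C8 centre or migration of the vinyl group into conjugation, or sluggish acylation by the methyl ester. The fallback sets out from 6 and comes back at 7, forming the C–C bond at the aldehyde oxidation level. Reduction of 6 (i-Bu2AlH, CH2Cl2, −78 °C) should give (S)-2-[(tert-butyldimethylsilyl)oxy]but-3-enal F6. Aldol addition of the lithium enolate of 4 (1.1 equiv, THF, −78 °C) should give the β-hydroxy ketone F7 as a mixture of carbinol epimers. Dess–Martin oxidation (NaHCO3, CH2Cl2) should then converge on 7.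

Further compounds
F1 | step 9 | (3S,7E)-5-bromo-3-[(tert-butyldimethylsilyl)oxy]-8-methoxy-10-phenyldeca-1,7-diene-4,6-dione | C=C[C@H](O[Si](C)(C)C(C)(C)C)C(=O)C(Br)C(=O)/C=C(/OC)CCc1ccccc1
F2 | step 9 | 3-bromo-2-[(1S)-1-[(tert-butyldimethylsilyl)oxy]prop-2-en-1-yl]-6-(2-phenylethyl)-4H-pyran-4-one | O=c1cc(CCc2ccccc2)oc([C@@H](O[Si](C)(C)C(C)(C)C)C=C)c1Br
F3 | step 9 | 2-[(1S)-1-[(tert-butyldimethylsilyl)oxy]prop-2-en-1-yl]-3-[(E)-3-hydroxyprop-1-en-1-yl]-6-(2-phenylethyl)-4H-pyran-4-one | O=c1cc(CCc2ccccc2)oc([C@@H](O[Si](C)(C)C(C)(C)C)C=C)c1/C=C/CO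
F4 | step 9 | (E)-3-{2-[(1S)-1-[(tert-butyldimethylsilyl)oxy]prop-2-en-1-yl]-4-oxo-6-(2-phenylethyl)-4H-pyran-3-yl}prop-2-en-1-yl methyl carbonate | O=c1cc(CCc2ccccc2)oc([C@@H](O[Si](C)(C)C(C)(C)C)C=C)c1/C=C/COC(=O)OC
F5 | step 11 | dialdehyde from 17 in which both vinyl groups are cut to formyl groups, configuration at both oxygen-bearing carbons unchanged | O=c1cc(CCc2ccccc2)oc([C@@H](O[Si](C)(C)C(C)(C)C)C=O)c1[C@H](Oc1cc3c(=O)cc(CCc4ccccc4)oc3cc1OCOC)C=O
F6 | step 4 | (S)-2-[(tert-butyldimethylsilyl)oxy]but-3-enal | O=C[C@@H](O[Si](C)(C)C(C)(C)C)C=C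
F7 | step 4 | (3S,7E)-3-[(tert-butyldimethylsilyl)oxy]-4-hydroxy-8-methoxy-10-phenyldeca-1,7-dien-6-one (C4 epimers) | C=C[C@H](O[Si](C)(C)C(C)(C)C)C(O)CC(=O)/C=C(/OC)CCc1ccccc1
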